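**Plan**

- In the target, C3 lies between the C4 ketone and C2, and C2 is benzylic and bonded to O1. The C2–C3 bond can therefore be made by a carbene on the carbon next to the C4 carbonyl inserting into a C–H bond of an O1–CH2–aryl ether.
- Retrosynthetic cuts, in order: the two O–Si bonds at O5 and O7; C2–C3 (ring C); the diazo group back to an aryl methyl ketone; the O1–CH2 ether bond; the two aryl–prenyl bonds of ring A. In the ring B fragment, the pyran ring of the chromene goes back to a propargyl ether of 4-hydroxybenzaldehyde.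
- Forward: ring A is diprenylated and silylated at O7. The chromene is built on 4-hydroxybenzaldehyde and the aldehyde is reduced. The two fragments are joined at O1 by Mitsunobu etherification, O5 is silylated and the methyl ketone becomes the diazoketone. Ring C closes last by C–H insertion, and fluoride frees the phenols.
- The only stereocentre, C2, is created in the insertion step under control of the chiral dirhodium carboxylate and is not touched afterwards.

Key step: step 9

Remark on the chemistry: the enantiomer of Rh2(PTTL)4 is chosen to give (2S) on this substrate.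

("Prenyl" = 3-methylbut-2-en-1-yl.)

**Route**

Step 1
Reactants: 1 2,4,6-trihydroxyacetophenone; 2 prenyl bromide
Product: 4 1-[2,4,6-trihydroxy-3,5-diprenylphenyl]ethanone, via 1-[2,4,6-trihydroxy-3-prenylphenyl]ethanone 3 (not isolated)
Conditions: 2 (2.2 equiv), 10% aq KOH, 0 °C → rt; chromatographic separation
Reagents that add atoms: prenyl bromide, CC(C)=CCBr
Why: Base-mediated C-alkylation of the ambident phloroglucinol phenoxide in water, where hydrogen bonding to oxygen steers the allylic bromide to the two free ring carbons in turn; mono- and over-alkylated material is removed by chromatography.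

Step 2
Reactants: 4 1-[2,4,6-trihydroxy-3,5-diprenylphenyl]ethanone; 5 triisopropylsilyl chloride
Product: 6 1-[2,6-dihydroxy-3,5-diprenyl-4-(triisopropylsilyloxy)phenyl]ethanone
Conditions: 5 (1.05 equiv), imidazole, DMF, 0 °C → rt
Reagents that add atoms: triisopropylsilyl chloride, CC(C)[Si](Cl)(C(C)C)C(C)C
Why: Selective phenol silylation: the para hydroxyl is the most acidic and the only one not hydrogen-bonded to the ketone, so it should react first while the two chelated ortho hydroxyls remain.

Step 3
Reactants: 7 4-hydroxybenzaldehyde; 8 3-chloro-3-methylbut-1-yne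
Product: 9 4-[(2-methylbut-3-yn-2-yl)oxy]benzaldehyde
Conditions: 8, DBU, CuCl2·2H2O (cat.), MeCN, 0 °C
Reagents that add atoms: 3-chloro-3-methylbut-1-yne, C#CC(C)(C)Cl
Why: Copper-catalysed O-alkylation of a phenol with a tertiary propargylic chloride, a standard entry to aryl 1,1-dimethylpropargyl ethers.

Step 4
Reactants: 9 4-[(2-methylbut-3-yn-2-yl)oxy]benzaldehyde
Product: 12 2,2-dimethyl-2H-chromene-6-carbaldehyde, via ortho-allenylphenol 10 (not isolated), via ortho-quinone methide 11 (not isolated)
Conditions: PhNEt2, 190 °C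
Reagents that add atoms: none
Why: Aromatic propargyl Claisen rearrangement to the ortho-allenylphenol, 1,5-hydrogen shift to the ortho-quinone methide and oxa-6π electrocyclisation close the dimethylpyran ring; the para formyl group leaves both ortho positions equivalent.

Step 5
Reactants: 12 2,2-dimethyl-2H-chromene-6-carbaldehyde
Product: 13 (2,2-dimethyl-2H-chromen-6-yl)methanol
Conditions: NaBH4, MeOH, 0 °C
Reagents that add atoms: none
Why: Borohydride 1,2-reduction of an aryl aldehyde; the chromene alkene is not reduced.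

Step 6
Reactants: 6 1-[2,6-dihydroxy-3,5-diprenyl-4-(triisopropylsilyloxy)phenyl]ethanone; 13 (2,2-dimethyl-2H-chromen-6-yl)methanol
Product: 14 1-[2-[(2,2-dimethyl-2H-chromen-6-yl)methoxy]-6-hydroxy-3,5-diprenyl-4-(triisopropylsilyloxy)phenyl]ethanone
Conditions: PPh3, DIAD, THF, 0 °C → rt
Reagents that add atoms: none
Why: Mitsunobu etherification of an acidic ortho-acylphenol with a primary benzylic alcohol under neutral conditions that spare the silyl ether; after the first ortho oxygen is alkylated the remaining hydroxyl is held more firmly by the ketone, which should stop the reaction at the mono-ether.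

Step 7
Reactants: 14 1-[2-[(2,2-dimethyl-2H-chromen-6-yl)methoxy]-6-hydroxy-3,5-diprenyl-4-(triisopropylsilyloxy)phenyl]ethanone; 15 triisopropylsilyl trifluoromethanesulfonate
Product: 16 1-[2-[(2,2-dimethyl-2H-chromen-6-yl)methoxy]-3,5-diprenyl-4,6-bis(triisopropylsilyloxy)phenyl]ethanone
Conditions: 15, 2,6-lutidine, CH2Cl2, 0 °C → rt
Reagents that add atoms: triisopropylsilyl trifluoromethanesulfonate, CC(C)[Si](OS(=O)(=O)C(F)(F)F)(C(C)C)C(C)C
Why: Silylation of a hindered, chelated phenol with a silyl triflate; 2,6-lutidine buffers the acid and is too weak a base to drive enol silylation of the methyl ketone at a useful rate.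

Step 8
Reactants: 16 1-[2-[(2,2-dimethyl-2H-chromen-6-yl)methoxy]-3,5-diprenyl-4,6-bis(triisopropylsilyloxy)phenyl]ethanone; 17 2,2,2-trifluoroethyl trifluoroacetate; 18 4-acetamidobenzenesulfonyl azide
Product: 20 2-diazo-1-[2-[(2,2-dimethyl-2H-chromen-6-yl)methoxy]-3,5-diprenyl-4,6-bis(triisopropylsilyloxy)phenyl]ethanone, via trifluoroacetyl β-diketone 19 (not isolated)
Conditions: LiN(SiMe3)2, THF, −78 °C; 17, −78 °C; aq HCl work-up; then 18, Et3N, H2O (1 equiv), MeCN, rt
Reagents that add atoms: 4-acetamidobenzenesulfonyl azide, CC(=O)Nc1ccc(cc1)S(=O)(=O)N=[N+]=[N-] (the two diazo nitrogens); 2,2,2-trifluoroethyl trifluoroacetate, O=C(OCC(F)(F)F)C(F)(F)F (trifluoroacetyl group of 19 only, lost again)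
Why: Detrifluoroacetylative diazo transfer (Danheiser variant of the Regitz reaction): the kinetic lithium enolate of the methyl ketone is C-acylated to the activated β-diketone 19, which accepts the diazo group from the sulfonyl azide and passes its trifluoroacetyl group to the sulfonamide, giving the terminal diazoketone.

Step 9
Reactants: 20 2-diazo-1-[2-[(2,2-dimethyl-2H-chromen-6-yl)methoxy]-3,5-diprenyl-4,6-bis(triisopropylsilyloxy)phenyl]ethanone
Product: 21 (2S)-5,7-bis(triisopropylsilyloxy)-6,8-diprenylflavanone bearing the 2,2-dimethyl-2H-chromen-6-yl group as ring B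
Conditions: Rh2(PTTL)4 (dirhodium tetrakis[N-phthaloyl-tert-leucinate], 2 mol %; enantiomer matched to the required C2 configuration), CH2Cl2, 0 °C, slow addition of 20 at high dilution
Reagents that add atoms: none
Why: The dirhodium tetracarboxylate expels N2 from 20, and the electrophilic carbenoid on divalent rhodium (carbene carbon = future C3) inserts through a concerted, asynchronous three-centre transition state with hydride-transfer character into one C–H bond of the O1–CH2–aryl group, forming C2–C3. The closest known reaction type is the chiral dirhodium carboxylate-catalysed intramolecular C–H insertion of ortho-alkoxyaryl α-diazoketones that gives 2-substituted chroman-4-ones. Ring C closes as a six-membered ring by 1,6-insertion, the usual 1,5-mode being unavailable because the fifth atom is the ether oxygen O1 itself. C2 is set by the chiral pocket of the four N-phthaloyl-tert-leucinate ligands, which differentiates the two enantiotopic benzylic hydrogens and should deliver the (2S) product. The step needs insertion to win over oxonium ylide formation at O1 or O5 and over alkene cyclopropanation: the targeted C–H bond is benzylic, α to oxygen and further activated by the para ether oxygen of ring B, the bulky triisopropylsilyl group shields O5 and offers no C–H bond within reach, and both prenyl groups sit meta to the acyl group so that intramolecular addition to them would need a meta-bridged ring. Slow addition at high dilution suppresses carbene dimerisation and intermolecular attack on the chromene alkene.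

Step 10
Reactants: 21 (2S)-5,7-bis(triisopropylsilyloxy)-6,8-diprenylflavanone bearing the 2,2-dimethyl-2H-chromen-6-yl group as ring B
Product: 23 (2S)-2-(2,2-dimethyl-2H-chromen-6-yl)-5,7-dihydroxy-6,8-diprenylchroman-4-one, via 7-O-silyl flavanone 22 (not isolated)
Conditions: Bu4NF, AcOH (1:1), THF, 0 °C → rt
Reagents that add atoms: none
Why: Fluoride cleaves both aryl silyl ethers, the peri-compressed O5 ether presumably first; the acetic acid buffer keeps phenoxide and enolate concentrations low, so that the flavanone should not open by retro-oxa-Michael reaction and C2 should keep its configuration.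

**Compound list**

1 | 2,4,6-trihydroxyacetophenone | CC(=O)c1c(O)cc(O)cc1O | starting material
2 | prenyl bromide (1-bromo-3-methylbut-2-ene) | CC(C)=CCBr | starting material
3 | 1-[2,4,6-trihydroxy-3-(3-methylbut-2-en-1-yl)phenyl]ethanone | CC(=O)c1c(O)cc(O)c(CC=C(C)C)c1O | intermediate
4 | 1-[2,4,6-trihydroxy-3,5-bis(3-methylbut-2-en-1-yl)phenyl]ethanone | CC(=O)c1c(O)c(CC=C(C)C)c(O)c(CC=C(C)C)c1O | intermediate
5 | triisopropylsilyl chloride | CC(C)[Si](Cl)(C(C)C)C(C)C | starting material
6 | 1-[2,6-dihydroxy-3,5-bis(3-methylbut-2-en-1-yl)-4-(triisopropylsilyloxy)phenyl]ethanone | CC(=O)c1c(O)c(CC=C(C)C)c(O[Si](C(C)C)(C(C)C)C(C)C)c(CC=C(C)C)c1O | intermediate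
7 | 4-hydroxybenzaldehyde | O=Cc1ccc(O)cc1 | starting material
8 | 3-chloro-3-methylbut-1-yne | C#CC(C)(C)Cl | starting material
9 | 4-[(2-methylbut-3-yn-2-yl)oxy]benzaldehyde | C#CC(C)(C)Oc1ccc(C=O)cc1 | intermediate
10 | 4-hydroxy-3-(3-methylbuta-1,2-dien-1-yl)benzaldehyde | CC(C)=C=Cc1cc(C=O)ccc1O | intermediate
11 | 3-(3-methylbut-2-en-1-ylidene)-4-oxocyclohexa-1,5-diene-1-carbaldehyde | O=CC1=CC(=CC=C(C)C)C(=O)C=C1 | intermediate
12 | 2,2-dimethyl-2H-chromene-6-carbaldehyde | CC1(C)C=Cc2cc(C=O)ccc2O1 | intermediate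
13 | (2,2-dimethyl-2H-chromen-6-yl)methanol | CC1(C)C=Cc2cc(CO)ccc2O1 | intermediate
14 | 1-[2-[(2,2-dimethyl-2H-chromen-6-yl)methoxy]-6-hydroxy-3,5-bis(3-methylbut-2-en-1-yl)-4-(triisopropylsilyloxy)phenyl]ethanone | CC(=O)c1c(O)c(CC=C(C)C)c(O[Si](C(C)C)(C(C)C)C(C)C)c(CC=C(C)C)c1OCc1ccc2c(c1)C=CC(C)(C)O2 | intermediate
15 | triisopropylsilyl trifluoromethanesulfonate | CC(C)[Si](OS(=O)(=O)C(F)(F)F)(C(C)C)C(C)C | starting material
16 | 1-[2-[(2,2-dimethyl-2H-chromen-6-yl)methoxy]-3,5-bis(3-methylbut-2-en-1-yl)-4,6-bis(triisopropylsilyloxy)phenyl]ethanone | CC(=O)c1c(O[Si](C(C)C)(C(C)C)C(C)C)c(CC=C(C)C)c(O[Si](C(C)C)(C(C)C)C(C)C)c(CC=C(C)C)c1OCc1ccc2c(c1)C=CC(C)(C)O2 | intermediate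
17 | 2,2,2-trifluoroethyl trifluoroacetate | O=C(OCC(F)(F)F)C(F)(F)F | starting material
18 | 4-acetamidobenzenesulfonyl azide | CC(=O)Nc1ccc(cc1)S(=O)(=O)N=[N+]=[N-] | starting material
19 | 1-[2-[(2,2-dimethyl-2H-chromen-6-yl)methoxy]-3,5-bis(3-methylbut-2-en-1-yl)-4,6-bis(triisopropylsilyloxy)phenyl]-4,4,4-trifluorobutane-1,3-dione | O=C(CC(=O)C(F)(F)F)c1c(O[Si](C(C)C)(C(C)C)C(C)C)c(CC=C(C)C)c(O[Si](C(C)C)(C(C)C)C(C)C)c(CC=C(C)C)c1OCc1ccc2c(c1)C=CC(C)(C)O2 | intermediate
20 | 2-diazo-1-[2-[(2,2-dimethyl-2H-chromen-6-yl)methoxy]-3,5-bis(3-methylbut-2-en-1-yl)-4,6-bis(triisopropylsilyloxy)phenyl]ethanone | [N-]=[N+]=CC(=O)c1c(O[Si](C(C)C)(C(C)C)C(C)C)c(CC=C(C)C)c(O[Si](C(C)C)(C(C)C)C(C)C)c(CC=C(C)C)c1OCc1ccc2c(c1)C=CC(C)(C)O2 | intermediate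
21 | (2S)-2-(2,2-dimethyl-2H-chromen-6-yl)-6,8-bis(3-methylbut-2-en-1-yl)-5,7-bis(triisopropylsilyloxy)-2,3-dihydro-4H-chromen-4-one | CC(C)=CCc1c(O[Si](C(C)C)(C(C)C)C(C)C)c(CC=C(C)C)c2c(c1O[Si](C(C)C)(C(C)C)C(C)C)C(=O)C[C@@H](c1ccc3c(c1)C=CC(C)(C)O3)O2 | intermediate
22 | (2S)-2-(2,2-dimethyl-2H-chromen-6-yl)-5-hydroxy-6,8-bis(3-methylbut-2-en-1-yl)-7-(triisopropylsilyloxy)-2,3-dihydro-4H-chromen-4-one | CC(C)=CCc1c(O[Si](C(C)C)(C(C)C)C(C)C)c(CC=C(C)C)c2c(c1O)C(=O)C[C@@H](c1ccc3c(c1)C=CC(C)(C)O3)O2 | intermediate
23 | (2S)-2-(2,2-dimethyl-2H-chromen-6-yl)-5,7-dihydroxy-6,8-bis(3-methylbut-2-en-1-yl)-2,3-dihydro-4H-chromen-4-one | CC(C)=CCc1c(O)c(CC=C(C)C)c2c(c1O)C(=O)C[C@@H](c1ccc3c(c1)C=CC(C)(C)O3)O2 | target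

**Step count**

Total: 10 steps. Longest linear sequence: 8 steps (steps 3, 4, 5, 6, 7, 8, 9, 10, from 4-hydroxybenzaldehyde); the ring A branch (steps 1 and 2) joins at step 6.

**Steps most likely to fail**

1. Step 9 (C–H insertion). The carbenoid may be trapped by the lone pair of O1 to give an oxonium ylide that undergoes a 1,2-shift of the electron-rich benzyl group, and the two enantiotopic hydrogens may be discriminated poorly. The fallback abandons the carbene and closes ring C by oxa-Michael addition; it sets out from 4 and 12 and comes back at 23. The 2- and 4-hydroxyls of 4 would be capped with MOMCl and i-Pr2NEt in CH2Cl2 to give 1-[2-hydroxy-4,6-bis(methoxymethoxy)-3,5-diprenylphenyl]ethanone F1. Claisen–Schmidt condensation of F1 with aldehyde 12 (KOH, EtOH–H2O, rt) would give the bis(methoxymethyl)-protected (E)-chalcone F2. Methanolysis (HCl, MeOH, 40 °C) would free the 2',4',6'-trihydroxychalcone F3. NaOAc in refluxing EtOH would close ring C to the racemic flavanone F4. Preparative HPLC on a chiral stationary phase would then deliver the (2S) enantiomer, which is 23.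

2. Step 1 (diprenylation). Alkylation of the phenoxide may not stop cleanly: O-alkylation, geminal dialkylation with loss of aromaticity and a statistical spread of mono- and dialkylated material would erode the throughput. The fallback sets out from 1 and returns at 4 by Friedel–Crafts prenylation with 2-methylbut-3-en-2-ol and BF3·OEt2 in dioxane at rt. Here the neutral arene is attacked by the allyl cation, so neither O-alkylation nor dearomatising dialkylation can take place. It passes through 3 again and makes no new compound (entry F0 below).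

3. Step 6 (Mitsunobu etherification). Coupling at a chelated, doubly ortho-substituted phenol may be slow, and the electron-rich benzylic oxyphosphonium ion may ionise and alkylate the reduced azodicarboxylate instead. The fallback sets out from 13 and 6 and returns at 14 by Williamson alkylation. Alcohol 13 would be converted with SOCl2 and pyridine in CH2Cl2 at 0 °C into 6-(chloromethyl)-2,2-dimethyl-2H-chromene F5. F5 would then alkylate one chelated hydroxyl of 6 with K2CO3 in refluxing acetone to give 14.

**Further compounds**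

F1 | step 9 | 1-[2-hydroxy-4,6-bis(methoxymethoxy)-3,5-bis(3-methylbut-2-en-1-yl)phenyl]ethanone | CC(=O)c1c(O)c(CC=C(C)C)c(OCOC)c(CC=C(C)C)c1OCOC
F2 | step 9 | (E)-3-(2,2-dimethyl-2H-chromen-6-yl)-1-[2-hydroxy-4,6-bis(methoxymethoxy)-3,5-bis(3-methylbut-2-en-1-yl)phenyl]prop-2-en-1-one | O=C(/C=C/c1ccc2c(c1)C=CC(C)(C)O2)c1c(O)c(CC=C(C)C)c(OCOC)c(CC=C(C)C)c1OCOC
F3 | step 9 | (E)-3-(2,2-dimethyl-2H-chromen-6-yl)-1-[2,4,6-trihydroxy-3,5-bis(3-methylbut-2-en-1-yl)phenyl]prop-2-en-1-one | O=C(/C=C/c1ccc2c(c1)C=CC(C)(C)O2)c1c(O)c(CC=C(C)C)c(O)c(CC=C(C)C)c1O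
F4 | step 9 | racemic 2-(2,2-dimethyl-2H-chromen-6-yl)-5,7-dihydroxy-6,8-bis(3-methylbut-2-en-1-yl)-2,3-dihydro-4H-chromen-4-one | CC(C)=CCc1c(O)c(CC=C(C)C)c2c(c1O)C(=O)CC(c1ccc3c(c1)C=CC(C)(C)O3)O2
F0 | step 1 | none | none
F5 | step 6 | 6-(chloromethyl)-2,2-dimethyl-2H-chromene | ClCc1ccc2c(c1)C=CC(C)(C)O2
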